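(The runs were computed from invented constants, noise included.)

Picture a one-step world: solid substrate leaves at a fixed amount per litre per day, whatever the loading, which is a zero-order loss.

| flask | solid substrate | coupling partner | remark | time |
|---|---|---|---|---|
| dusk | 0.34 M | 0.60 M | run made earlier |  |
| midnight | 0.75 M | 0.60 M | run made earlier |  |
| flask | 0.50 M | 0.600 M |  | 12 d |

- dusk (time / d: solid substrate / %, single product / %, double product / %): 0.500: 92, 4, 0; 1.67: 87, 3, 1; 2.50: 77, 7, 2; 4.00: 72, 8, 5; 6.00: 59, 13, 7; 8.00: 45, 10, 9; 10.0: 36, 14, 12
- midnight (time / d: solid substrate / %, single product / %, double product / %): 0.833: 97, 0, 0; 1.25: 95, 0, 0; 1.67: 92, 0, 0; 2.50: 93, 3, 0; 4.00: 87, 5, 2; 6.00: 81, 5, 2; 10.0: 73, 6, 6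

(scatter of a reading: 2 percentage points)

- solid, in amounts per volume of the solution: solid substrate
- the analysis behind the earlier runs scatters by 2 percentage points, standard deviation
- at the start none of the solid substrate is in solution

- amount of solid substrate at 12 d, in percent of the solid substrate charged (only what is still solid)
- amount of single product at 12 d, in percent of the solid substrate charged
- amount of double product at 12 d, in percent of the solid substrate charged
- amount of triple product at 12 d, in percent of the solid substrate charged

The two runs come near that picture. Over 10.0 d the readings give a loss of 0.0218 M d⁻¹ for the dusk run and 0.0203 M d⁻¹ for the midnight run, though midnight was charged with twice as much solid. Take the mean, 0.0210 M d⁻¹, and fold it with time and charge into one number. For the asked flask, this estimate puts 50.4 % of the charge out of the solid by 12 d. This is the burn-off number, mean loss times time over charge, and you read the solid left straight off it: I commit to 49.6 % still solid.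

Is one number enough? At 6.00 d it gives 62.9 % for the dusk run, which read 59 %, and 83.2 % for the midnight run, which read 81 %, with a scatter of 2 percentage points. So it serves for the solid, running slightly high at that time, but it says nothing about how the lost solid divides among the products.

The forecast reasons alike, “Solid loss is roughly zero order and independent of loading”, yet it keeps more solid than I do: 52 %, with 10 % single, 12 % double and 20 % triple product.

The asked flask gives 50.2 % solid, 8.65 % single, 10.7 % double and 10.7 % triple product.

    starting material + coupling partner → single product + released group (k = 0.0503 L mol⁻¹ h⁻¹)
    coupling partner + single product → double product + released group (k = 0.0521 L mol⁻¹ h⁻¹)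
    coupling partner + double product ⇌ triple product + released group (K = 1.98, k = 0.0641 L mol⁻¹ h⁻¹)
    solid substrate ⇌ starting material, rate k4*(cs4 - [starting material]) while solid is left; crystals form when [starting material] > cs4 (solubility = 0.0720 M, k = 0.0255 h⁻¹)
    double product ⇌ isomer of the product (K = 1.46, k = 0.0134 h⁻¹)

In the asked flask 49.8 % of the charge has left the solid, against the number's 50.4 %. Its triple product lies below the forecast's, and it also holds 9.70 % isomer of the product. Now take the neighbour flask charged with 2.0 M of solid substrate. The same loss over the same time gives a burn-off number of 12.6 %, so 87.4 % should stay solid, and that neighbour flask shows 87.6 %. Its triple product stands at 2.67 %, a quarter of the asked flask's 10.7 %.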